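Numbering: arene C1 (OH), C2 (CH3), C3 (H), C4 (OCH3), C5 (H), C6 (chain); chain C1′ (benzylic) to C16′. Cuts, last-formed first: O–Si at C5′ and C12′, C1–O (made from C1–B), then ring bonds C1–C2 and C5–C6, which separate an alkynyl boronate (C1, C6 and the whole chain) from a 2-pyrone.
Enabling feature: the ring edge C2(CH3)–C3(H)–C4(OCH3)–C5(H) is the C6–C5–C4–C3 diene of commercial 4-methoxy-6-methyl-2-pyrone, so the alkyne supplies only C1 and C6 and the lactone bridge leaves as CO2.
Chain cuts: C(sp)–C1′, C1′–C2′ and C3′–CH3, C4′–C5′, C14′=C15′, C12′–C13′; what remains is geranyl acetate, whose C1–C8 become C5′–C12′.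
Forward order: the chain grows linearly from geranyl acetate, first at the C12′ end, then from C5′ out to the alkyne; the only ring, the arene, closes in step 15, then C–B oxidation and desilylation.
Stereochemistry: C12′ (R) from reagent-controlled allylboration, C5′ (R) from catalyst-controlled propargylboration; 6′E and 10′E come from geranyl acetate, 2′E from syn-methylalumination.

Key step: step 15

Assumption: the melt of excess pyrone is taken to bring the cycloaddition into the 150 °C range, below the temperatures at which acyclic 3-siloxy-1,5-dienes with fully substituted termini should undergo Cope rearrangement at a significant rate.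
Abbreviations: TBS = tert-butyldimethylsilyl, TBSO = tert-butyldimethylsilyloxy, Bpin = 4,4,5,5-tetramethyl-1,3,2-dioxaborolan-2-yl, Ipc = isopinocampheyl.

Step 1
Reactants: 1 geranyl acetate
Product: 2 (2E,6E)-8-hydroxy-3,7-dimethylocta-2,6-dien-1-yl acetate
Conditions: SeO2 (cat.), t-BuOOH, salicylic acid (cat.), CH2Cl2, rt
Reagents that add atoms: selenium dioxide, O=[Se]=O (catalytic oxygen carrier); tert-butyl hydroperoxide, CC(C)(C)OO (stoichiometric oxygen source)
Why: Riley-type allylic oxidation (ene reaction of SeO2, then [2,3]-sigmatropic shift) should hydroxylate the E-methyl of the terminal, most electron-rich trisubstituted alkene, the 2,3-alkene being deactivated by the allylic acetate.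

Step 2
Reactants: 2 (2E,6E)-8-hydroxy-3,7-dimethylocta-2,6-dien-1-yl acetate
Product: 3 (2E,6E)-3,7-dimethyl-8-oxoocta-2,6-dien-1-yl acetate
Conditions: MnO2, CH2Cl2, rt
Reagents that add atoms: none
Why: MnO2 oxidation is selective for primary allylic alcohols under neutral conditions, so the E-enal should form without alkene isomerisation or loss of the acetate.

Step 3
Reactants: 3 (2E,6E)-3,7-dimethyl-8-oxoocta-2,6-dien-1-yl acetate
Product: 5 (2E,6E,8R)-8-hydroxy-3,7-dimethylundeca-2,6,10-trien-1-yl acetate, via borinate 4 (not isolated)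
Conditions: (+)-Ipc2BOMe, allylMgBr (slight deficit), Et2O, −78 °C → rt; then 3, Et2O, −78 °C; pH 7 buffer (NaH2PO4/Na2HPO4), MeOH, 30% H2O2, 0 °C → rt
Reagents that add atoms: allylmagnesium bromide, C=CC[Mg]Br, delivered as B-allylbis(isopinocampheyl)borane of the (−)-α-pinene series, C=CCB([C@H]1C[C@H]2C[C@@H]([C@@H]1C)C2(C)C)[C@H]1C[C@H]2C[C@@H]([C@@H]1C)C2(C)C
Why: Brown allylboration through a closed chair transition state transfers allyl to the Re face of the enal under control of the isopinocampheyl groups (the series that gives (R)-1-phenylbut-3-en-1-ol from benzaldehyde), which sets C12′ as R, and the buffered peroxide work-up spares the acetate.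

Step 4
Reactants: 5 (2E,6E,8R)-8-hydroxy-3,7-dimethylundeca-2,6,10-trien-1-yl acetate
Product: 6 (2E,6E,8R)-8-(tert-butyldimethylsilyloxy)-3,7-dimethylundeca-2,6,10-trien-1-yl acetate
Conditions: TBSCl, imidazole, DMF, rt
Reagents that add atoms: tert-butyldimethylsilyl chloride, CC(C)(C)[Si](C)(C)Cl
Why: Imidazole-promoted silylation of the secondary alcohol masks the C12′ oxygen, itself allylic, against the later MnO2 oxidation and the organometallic steps.

Step 5
Reactants: 6 (2E,6E,8R)-8-(tert-butyldimethylsilyloxy)-3,7-dimethylundeca-2,6,10-trien-1-yl acetate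
Product: 7 (2E,6E,8R)-8-(tert-butyldimethylsilyloxy)-3,7,11-trimethyldodeca-2,6,10-trien-1-yl acetate
Conditions: 2-methyl-2-butene (large excess), (H2IMes)(PCy3)Cl2Ru=CHPh (second-generation Grubbs catalyst, 5 mol %), CH2Cl2, 35 °C, closed vessel
Reagents that add atoms: 2-methyl-2-butene, CC=C(C)C
Why: Olefin cross-metathesis with excess 2-methyl-2-butene converts the monosubstituted vinyl group into the prenyl terminus, while the trisubstituted alkenes of the chain are too hindered to enter the catalytic cycle at a comparable rate.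

Step 6
Reactants: 7 (2E,6E,8R)-8-(tert-butyldimethylsilyloxy)-3,7,11-trimethyldodeca-2,6,10-trien-1-yl acetate
Product: 8 (2E,6E,8R)-8-(tert-butyldimethylsilyloxy)-3,7,11-trimethyldodeca-2,6,10-trien-1-ol
Conditions: K2CO3 (cat.), MeOH, 0 °C → rt
Reagents that add atoms: none
Why: Base-catalysed transesterification with methanol removes the primary acetate and leaves the secondary TBS ether untouched.

Step 7
Reactants: 8 (2E,6E,8R)-8-(tert-butyldimethylsilyloxy)-3,7,11-trimethyldodeca-2,6,10-trien-1-ol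
Product: 9 (2E,6E,8R)-8-(tert-butyldimethylsilyloxy)-3,7,11-trimethyldodeca-2,6,10-trienal
Conditions: MnO2, CH2Cl2, rt
Reagents that add atoms: none
Why: MnO2 oxidation of the primary allylic alcohol should give the E-enal cleanly, the only other allylic oxygen being silylated.

Step 8
Reactants: 9 (2E,6E,8R)-8-(tert-butyldimethylsilyloxy)-3,7,11-trimethyldodeca-2,6,10-trienal
Product: 11 (4R,5E,9E,11R)-11-(tert-butyldimethylsilyloxy)-6,10,14-trimethylpentadeca-5,9,13-trien-1-yn-4-ol, via borate ester 10 (not isolated)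
Conditions: allenyl-Bpin (1.5 equiv), (R)-TRIP [(R)-3,3′-bis(2,4,6-triisopropylphenyl)-1,1′-binaphthyl-2,2′-diyl hydrogen phosphate, 10 mol %], 4 Å MS, toluene, 0 °C → rt; aq. NaHCO3
Reagents that add atoms: allenylboronic acid pinacol ester, C=C=CB1OC(C)(C)C(C)(C)O1
Why: Chiral phosphoric acid-catalysed propargylboration proceeds through a six-membered SE2′ transition state held by hydrogen bonds from the acid to a boronate oxygen and the formyl hydrogen, and the (R)-catalyst is expected to direct the propargyl group to the Re face (as for (R)-1-phenylbut-3-yn-1-ol from benzaldehyde), setting C5′ as R independently of the remote C12′ centre.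

Step 9
Reactants: 11 (4R,5E,9E,11R)-11-(tert-butyldimethylsilyloxy)-6,10,14-trimethylpentadeca-5,9,13-trien-1-yn-4-ol
Product: 12 (4R,5E,9E,11R)-4,11-bis(tert-butyldimethylsilyloxy)-6,10,14-trimethylpentadeca-5,9,13-trien-1-yne
Conditions: TBSCl, imidazole, DMF, rt
Reagents that add atoms: tert-butyldimethylsilyl chloride, CC(C)(C)[Si](C)(C)Cl
Why: Standard silyl ether formation gives a second TBS group, so that both carbinols are later released in one fluoride step and the C5′ oxygen tolerates AlMe3, n-BuLi and heat.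

Step 10
Reactants: 12 (4R,5E,9E,11R)-4,11-bis(tert-butyldimethylsilyloxy)-6,10,14-trimethylpentadeca-5,9,13-trien-1-yne
Product: 15 (2E,5R,6E,10E,12R)-5,12-bis(tert-butyldimethylsilyloxy)-3,7,11,15-tetramethylhexadeca-2,6,10,14-tetraen-1-ol, via alkenylalane 13 (not isolated), via lithium alanate 14 (not isolated)
Conditions: AlMe3, Cp2ZrCl2 (cat.), CH2Cl2, 0 °C → rt; volatiles removed; n-BuLi, hexane/THF, −78 → 0 °C; (CH2O)n, THF, rt; aq. KNaC4H4O6
Reagents that add atoms: trimethylaluminium, C[Al](C)C; paraformaldehyde (as formaldehyde), C=O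
Why: Zirconium-catalysed methylalumination (Negishi carboalumination) adds CH3 and Al syn across the terminal alkyne with methyl on the internal carbon, and the derived alanate is hydroxymethylated by formaldehyde with retention, which fixes the 2′E geometry.

Step 11
Reactants: 15 (2E,5R,6E,10E,12R)-5,12-bis(tert-butyldimethylsilyloxy)-3,7,11,15-tetramethylhexadeca-2,6,10,14-tetraen-1-ol
Product: 17 (2E,5R,6E,10E,12R)-1-bromo-5,12-bis(tert-butyldimethylsilyloxy)-3,7,11,15-tetramethylhexadeca-2,6,10,14-tetraene, via mesylate 16 (not isolated)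
Conditions: MsCl, Et3N, CH2Cl2, −40 °C; LiBr, THF, −40 → 0 °C; used crude
Reagents that add atoms: lithium bromide, [Li+].[Br-]
Why: Mesylation followed by Finkelstein-type SN2 displacement with bromide at the primary allylic carbon should give the E-allylic bromide without allylic transposition at low temperature.

Step 12
Reactants: 17 (2E,5R,6E,10E,12R)-1-bromo-5,12-bis(tert-butyldimethylsilyloxy)-3,7,11,15-tetramethylhexadeca-2,6,10,14-tetraene; 18 trimethylsilylacetylene
Product: 19 (4E,7R,8E,12E,14R)-7,14-bis(tert-butyldimethylsilyloxy)-5,9,13,17-tetramethyl-1-(trimethylsilyl)octadeca-4,8,12,16-tetraen-1-yne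
Conditions: 18 (3 equiv), CuI (cat.), NaI (cat.), K2CO3, DMF, rt
Reagents that add atoms: none
Why: Copper-catalysed substitution of an allylic halide by a copper acetylide formed in situ under carbonate base is a standard route to skipped (1,4-) enynes and should occur at the unhindered primary carbon (SN2, not SN2′) with the alkene geometry kept.

Step 13
Reactants: 19 (4E,7R,8E,12E,14R)-7,14-bis(tert-butyldimethylsilyloxy)-5,9,13,17-tetramethyl-1-(trimethylsilyl)octadeca-4,8,12,16-tetraen-1-yne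
Product: 20 (4E,7R,8E,12E,14R)-7,14-bis(tert-butyldimethylsilyloxy)-5,9,13,17-tetramethyloctadeca-4,8,12,16-tetraen-1-yne
Conditions: K2CO3 (cat.), MeOH/THF, 0 °C → rt
Reagents that add atoms: none
Why: Carbonate-catalysed methanolysis cleaves the C(sp)–Si bond selectively over the two TBS ethers and is mild enough not to isomerise the skipped enyne.

Step 14
Reactants: 20 (4E,7R,8E,12E,14R)-7,14-bis(tert-butyldimethylsilyloxy)-5,9,13,17-tetramethyloctadeca-4,8,12,16-tetraen-1-yne; 21 2-isopropoxy-4,4,5,5-tetramethyl-1,3,2-dioxaborolane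
Product: 24 2-[(4E,7R,8E,12E,14R)-7,14-bis(tert-butyldimethylsilyloxy)-5,9,13,17-tetramethyloctadeca-4,8,12,16-tetraen-1-yn-1-yl]-4,4,5,5-tetramethyl-1,3,2-dioxaborolane, via lithium acetylide 22 (not isolated), via lithium borate 23 (not isolated)
Conditions: n-BuLi, THF, −78 °C; 21, −78 °C; HCl·Et2O (1 equiv), −78 °C → rt; filtration under argon, no chromatography
Reagents that add atoms: none
Why: Deprotonation of the terminal alkyne (far more acidic than the doubly activated C1′ methylene), borylation of the acetylide with the isopropoxy boronate and collapse of the ate complex with anhydrous acid is the standard preparation of alkynyl pinacolboronates.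

Step 15
Reactants: 24 2-[(4E,7R,8E,12E,14R)-7,14-bis(tert-butyldimethylsilyloxy)-5,9,13,17-tetramethyloctadeca-4,8,12,16-tetraen-1-yn-1-yl]-4,4,5,5-tetramethyl-1,3,2-dioxaborolane; 25 4-methoxy-6-methyl-2H-pyran-2-one
Product: 27 2-{2-[(2E,5R,6E,10E,12R)-5,12-bis(tert-butyldimethylsilyloxy)-3,7,11,15-tetramethylhexadeca-2,6,10,14-tetraen-1-yl]-4-methoxy-6-methylphenyl}-4,4,5,5-tetramethyl-1,3,2-dioxaborolane, via bicyclic lactone 26 (not isolated)
Conditions: 25 (10 equiv, melt), 1,2-dichlorobenzene (minimum), BHT (cat.), argon, sealed tube, 150 °C; excess 25 recovered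
Reagents that add atoms: none
Why: The pyrone acts as a cyclic diene whose termini C3 and C6 add across the boron-bearing triple bond in a concerted but asynchronous [4+2] cycloaddition to the bridged lactone 26, which at this temperature expels CO2 by retro-[4+2] and is thereby aromatised irreversibly. The closest known reaction type is the thermal benzannulation of 2-pyrones with alkynyl pinacolboronates to aryl boronates (Diels–Alder/retro-Diels–Alder sequence). The benzene ring closes by intermolecular two-bond annulation, ring bonds C1–C2 and C5–C6 forming in the same cycloaddition while the O–C(=O) bridge is only transient. No stereocentre is created in 27: the two bridgehead centres of 26 disappear with CO2, and C5′ and C12′ are remote and untouched. The step needs regiocontrol and chemoselectivity: the ring oxygen and the 4-methoxy group both polarise the diene so that pyrone C3 is its nucleophilic terminus, which pairs with the alkyne carbon β to the empty boron orbital (the one bearing C1′) and so places boron at C1 beside the C2 methyl, and the four unactivated trisubstituted alkenes cannot compete with the alkyne as dienophiles. Running the reaction in the melt of excess 25 raises the bimolecular rate so that about 150 °C should suffice, which keeps the two 3-siloxy-1,5-diene units below the range of the Cope rearrangement.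

Step 16
Reactants: 27 2-{2-[(2E,5R,6E,10E,12R)-5,12-bis(tert-butyldimethylsilyloxy)-3,7,11,15-tetramethylhexadeca-2,6,10,14-tetraen-1-yl]-4-methoxy-6-methylphenyl}-4,4,5,5-tetramethyl-1,3,2-dioxaborolane
Product: 28 2-[(2E,5R,6E,10E,12R)-5,12-bis(tert-butyldimethylsilyloxy)-3,7,11,15-tetramethylhexadeca-2,6,10,14-tetraen-1-yl]-4-methoxy-6-methylphenol
Conditions: 30% H2O2, aq. NaOH, THF, 0 °C → rt, argon
Reagents that add atoms: hydrogen peroxide, OO
Why: Oxidation of the aryl C–B bond by hydroperoxide anion (1,2-aryl shift from boron to oxygen, then hydrolysis) replaces boron by OH at the same carbon and does not touch isolated trisubstituted alkenes or silyl ethers.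

Step 17
Reactants: 28 2-[(2E,5R,6E,10E,12R)-5,12-bis(tert-butyldimethylsilyloxy)-3,7,11,15-tetramethylhexadeca-2,6,10,14-tetraen-1-yl]-4-methoxy-6-methylphenol
Product: 29 2-[(2E,5R,6E,10E,12R)-5,12-dihydroxy-3,7,11,15-tetramethylhexadeca-2,6,10,14-tetraen-1-yl]-4-methoxy-6-methylphenol (CNP0269739.1)
Conditions: TBAF, THF, 0 °C → rt, argon; aq. NH4Cl
Reagents that add atoms: none
Why: Fluoride-induced desilylation, driven by Si–F bond formation, cleaves both secondary TBS ethers without affecting the allylic stereocentres or the alkene geometries.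

Compound list
1 | geranyl acetate, (2E)-3,7-dimethylocta-2,6-dien-1-yl acetate | CC(C)=CCC/C(C)=C/COC(C)=O | starting material
2 | (2E,6E)-8-hydroxy-3,7-dimethylocta-2,6-dien-1-yl acetate | CC(=O)OC/C=C(\C)CC/C=C(\C)CO | intermediate
3 | (2E,6E)-3,7-dimethyl-8-oxoocta-2,6-dien-1-yl acetate | CC(=O)OC/C=C(\C)CC/C=C(\C)C=O | intermediate
4 | bis(isopinocampheyl)borinate of 5 (O–B(Ipc)2 at C8, Ipc from (−)-α-pinene) | CC(=O)OC/C=C(\C)CC/C=C(\C)[C@H](OB([C@H]1C[C@H]2C[C@@H]([C@@H]1C)C2(C)C)[C@H]1C[C@H]2C[C@@H]([C@@H]1C)C2(C)C)CC=C | intermediate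
5 | (2E,6E,8R)-8-hydroxy-3,7-dimethylundeca-2,6,10-trien-1-yl acetate | CC(=O)OC/C=C(\C)CC/C=C(\C)[C@H](O)CC=C | intermediate
6 | (2E,6E,8R)-8-(TBSO)-3,7-dimethylundeca-2,6,10-trien-1-yl acetate | CC(=O)OC/C=C(\C)CC/C=C(\C)[C@H](O[Si](C)(C)C(C)(C)C)CC=C | intermediate
7 | (2E,6E,8R)-8-(TBSO)-3,7,11-trimethyldodeca-2,6,10-trien-1-yl acetate | CC(=O)OC/C=C(\C)CC/C=C(\C)[C@H](O[Si](C)(C)C(C)(C)C)CC=C(C)C | intermediate
8 | (2E,6E,8R)-8-(TBSO)-3,7,11-trimethyldodeca-2,6,10-trien-1-ol | OC/C=C(\C)CC/C=C(\C)[C@H](O[Si](C)(C)C(C)(C)C)CC=C(C)C | intermediate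
9 | (2E,6E,8R)-8-(TBSO)-3,7,11-trimethyldodeca-2,6,10-trienal | O=C/C=C(\C)CC/C=C(\C)[C@H](O[Si](C)(C)C(C)(C)C)CC=C(C)C | intermediate
10 | pinacol borate ester of 11 (O–Bpin at C4) | C#CC[C@@H](OB1OC(C)(C)C(C)(C)O1)/C=C(\C)CC/C=C(\C)[C@H](O[Si](C)(C)C(C)(C)C)CC=C(C)C | intermediate
11 | (4R,5E,9E,11R)-11-(TBSO)-6,10,14-trimethylpentadeca-5,9,13-trien-1-yn-4-ol | C#CC[C@@H](O)/C=C(\C)CC/C=C(\C)[C@H](O[Si](C)(C)C(C)(C)C)CC=C(C)C | intermediate
12 | (4R,5E,9E,11R)-4,11-bis(TBSO)-6,10,14-trimethylpentadeca-5,9,13-trien-1-yne | C#CC[C@@H](O[Si](C)(C)C(C)(C)C)/C=C(\C)CC/C=C(\C)[C@H](O[Si](C)(C)C(C)(C)C)CC=C(C)C | intermediate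
13 | dimethyl[(1E,4R,5E,9E,11R)-4,11-bis(TBSO)-2,6,10,14-tetramethylpentadeca-1,5,9,13-tetraen-1-yl]alane | C[Al](C)/C=C(\C)C[C@@H](O[Si](C)(C)C(C)(C)C)/C=C(\C)CC/C=C(\C)[C@H](O[Si](C)(C)C(C)(C)C)CC=C(C)C | intermediate
14 | lithium butyl(dimethyl)alkenylaluminate derived from 13 | [Li+].CCCC[Al-](C)(C)/C=C(\C)C[C@@H](O[Si](C)(C)C(C)(C)C)/C=C(\C)CC/C=C(\C)[C@H](O[Si](C)(C)C(C)(C)C)CC=C(C)C | intermediate
15 | (2E,5R,6E,10E,12R)-5,12-bis(TBSO)-3,7,11,15-tetramethylhexadeca-2,6,10,14-tetraen-1-ol | OC/C=C(\C)C[C@@H](O[Si](C)(C)C(C)(C)C)/C=C(\C)CC/C=C(\C)[C@H](O[Si](C)(C)C(C)(C)C)CC=C(C)C | intermediate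
16 | methanesulfonate of 15 | CS(=O)(=O)OC/C=C(\C)C[C@@H](O[Si](C)(C)C(C)(C)C)/C=C(\C)CC/C=C(\C)[C@H](O[Si](C)(C)C(C)(C)C)CC=C(C)C | intermediate
17 | (2E,5R,6E,10E,12R)-1-bromo-5,12-bis(TBSO)-3,7,11,15-tetramethylhexadeca-2,6,10,14-tetraene | BrC/C=C(\C)C[C@@H](O[Si](C)(C)C(C)(C)C)/C=C(\C)CC/C=C(\C)[C@H](O[Si](C)(C)C(C)(C)C)CC=C(C)C | intermediate
18 | trimethylsilylacetylene | C[Si](C)(C)C#C | starting material
19 | (4E,7R,8E,12E,14R)-7,14-bis(TBSO)-5,9,13,17-tetramethyl-1-(trimethylsilyl)octadeca-4,8,12,16-tetraen-1-yne | C[Si](C)(C)C#CC/C=C(\C)C[C@@H](O[Si](C)(C)C(C)(C)C)/C=C(\C)CC/C=C(\C)[C@H](O[Si](C)(C)C(C)(C)C)CC=C(C)C | intermediate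
20 | (4E,7R,8E,12E,14R)-7,14-bis(TBSO)-5,9,13,17-tetramethyloctadeca-4,8,12,16-tetraen-1-yne | C#CC/C=C(\C)C[C@@H](O[Si](C)(C)C(C)(C)C)/C=C(\C)CC/C=C(\C)[C@H](O[Si](C)(C)C(C)(C)C)CC=C(C)C | intermediate
21 | 2-isopropoxy-4,4,5,5-tetramethyl-1,3,2-dioxaborolane | CC(C)OB1OC(C)(C)C(C)(C)O1 | starting material
22 | lithium acetylide of 20 | [Li]C#CC/C=C(\C)C[C@@H](O[Si](C)(C)C(C)(C)C)/C=C(\C)CC/C=C(\C)[C@H](O[Si](C)(C)C(C)(C)C)CC=C(C)C | intermediate
23 | lithium alkynyl(isopropoxy)pinacolborate from 22 and 21 | [Li+].CC(C)O[B-]1(C#CC/C=C(\C)C[C@@H](O[Si](C)(C)C(C)(C)C)/C=C(\C)CC/C=C(\C)[C@H](O[Si](C)(C)C(C)(C)C)CC=C(C)C)OC(C)(C)C(C)(C)O1 | intermediate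
24 | alkynyl pinacolboronate, 2-[(4E,7R,8E,12E,14R)-7,14-bis(TBSO)-5,9,13,17-tetramethyloctadeca-4,8,12,16-tetraen-1-yn-1-yl]-4,4,5,5-tetramethyl-1,3,2-dioxaborolane | CC1(C)OB(OC1(C)C)C#CC/C=C(\C)C[C@@H](O[Si](C)(C)C(C)(C)C)/C=C(\C)CC/C=C(\C)[C@H](O[Si](C)(C)C(C)(C)C)CC=C(C)C | intermediate
25 | 4-methoxy-6-methyl-2H-pyran-2-one | COC1=CC(=O)OC(C)=C1 | starting material
26 | 5-[(2E,5R,6E,10E,12R)-5,12-bis(TBSO)-3,7,11,15-tetramethylhexadeca-2,6,10,14-tetraen-1-yl]-8-methoxy-1-methyl-6-Bpin-2-oxabicyclo[2.2.2]octa-5,7-dien-3-one (both bridgehead diastereomers) | O=C1OC2(C)C=C(OC)C1C(C/C=C(\C)C[C@@H](O[Si](C)(C)C(C)(C)C)/C=C(\C)CC/C=C(\C)[C@H](O[Si](C)(C)C(C)(C)C)CC=C(C)C)=C2B1OC(C)(C)C(C)(C)O1 | intermediate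
27 | aryl pinacolboronate, 2-{2-[(2E,5R,6E,10E,12R)-5,12-bis(TBSO)-3,7,11,15-tetramethylhexadeca-2,6,10,14-tetraen-1-yl]-4-methoxy-6-methylphenyl}-4,4,5,5-tetramethyl-1,3,2-dioxaborolane | COc1cc(C)c(B2OC(C)(C)C(C)(C)O2)c(C/C=C(\C)C[C@@H](O[Si](C)(C)C(C)(C)C)/C=C(\C)CC/C=C(\C)[C@H](O[Si](C)(C)C(C)(C)C)CC=C(C)C)c1 | intermediate
28 | 2-[(2E,5R,6E,10E,12R)-5,12-bis(TBSO)-3,7,11,15-tetramethylhexadeca-2,6,10,14-tetraen-1-yl]-4-methoxy-6-methylphenol | COc1cc(C)c(O)c(C/C=C(\C)C[C@@H](O[Si](C)(C)C(C)(C)C)/C=C(\C)CC/C=C(\C)[C@H](O[Si](C)(C)C(C)(C)C)CC=C(C)C)c1 | intermediate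
29 | 2-[(2E,5R,6E,10E,12R)-5,12-dihydroxy-3,7,11,15-tetramethylhexadeca-2,6,10,14-tetraen-1-yl]-4-methoxy-6-methylphenol (CNP0269739.1) | COc1cc(C)c(O)c(C/C=C(\C)C[C@@H](O)/C=C(\C)CC/C=C(\C)[C@H](O)CC=C(C)C)c1 | target

Total step count: 17. Longest linear sequence: 17 steps (1 to 29); 18, 21 and 25 are bought and enter directly.

Steps most likely to fail

Step 15. The donor-substituted pyrone is a reluctant diene, so the cycloaddition may be too slow at a temperature the chain tolerates. Regiocontrol may erode, and prolonged heating may start siloxy-Cope rearrangement or protodeboronation. The fallback gives up ring construction and joins a purchased arene to the chain at C6–C1′; it sets out from bromide 17. Commercial 4-methoxy-2-methylphenol is brominated at its only free ortho position (NBS, i-Pr2NH cat., CH2Cl2, 0 °C) to give 2-bromo-4-methoxy-6-methylphenol F1. MeLi (1 equiv) and then t-BuLi (2 equiv) in Et2O at −78 °C convert F1, by deprotonation and bromine–lithium exchange, into lithium 2-lithio-4-methoxy-6-methylphenoxide F2. With catalytic CuBr·SMe2, F2 is alkylated at carbon by 17 (SN2 at the primary allylic carbon, E geometry kept) and gives phenol 28 after aqueous work-up. The route is rejoined at 28, and steps 12 to 16 are not needed.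

Step 8. Propargyl transfer to the β,β-disubstituted enal may be slow, facial selectivity may be incomplete, and some allenyl carbinol may form. The fallback sets out from enal 9 and builds C1′–C4′ in one operation by a vinylogous Mukaiyama aldol addition. The silyl dienol ether of ethyl 3-methylbut-2-enoate adds through its γ-carbon under SiCl4/chiral bisphosphoramide Lewis-base catalysis (i-Pr2NEt, CH2Cl2, −78 °C, catalyst enantiomer chosen for Re-face attack). This should give ethyl (2E,5R,6E,10E,12R)-12-(tert-butyldimethylsilyloxy)-5-hydroxy-3,7,11,15-tetramethylhexadeca-2,6,10,14-tetraenoate F3 with the 2′E alkene already in place. Silylation (TBSCl, imidazole, DMF) gives the bis-silyl ether ethyl (2E,5R,6E,10E,12R)-5,12-bis(tert-butyldimethylsilyloxy)-3,7,11,15-tetramethylhexadeca-2,6,10,14-tetraenoate F4. DIBAL-H (CH2Cl2, −78 °C) reduces the ester to allylic alcohol 15, where the route is rejoined; steps 8 to 10 are bypassed.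

Step 12. Substitution may partly take the SN2′ course, the allylic bromide may lose its E geometry through bromide exchange, and the skipped enyne may isomerise to the conjugated allene under base. The fallback forms the C1′–C2′ bond instead of the C(sp)–C1′ bond; it sets out from alkyne 12. Its alane 13 (first operation of step 10) is quenched with I2 (THF, −30 °C) to give (1E,4R,5E,9E,11R)-4,11-bis(tert-butyldimethylsilyloxy)-1-iodo-2,6,10,14-tetramethylpentadeca-1,5,9,13-tetraene F5. Iodine–lithium exchange (t-BuLi, 2 equiv, Et2O, −78 °C) gives the alkenyllithium [(1E,4R,5E,9E,11R)-4,11-bis(tert-butyldimethylsilyloxy)-2,6,10,14-tetramethylpentadeca-1,5,9,13-tetraen-1-yl]lithium F6. With catalytic CuI, F6 is alkylated by 3-bromo-1-(trimethylsilyl)prop-1-yne; the silyl group blocks attack at the alkyne terminus, so the alkyne and not the allene should form. The product is 19, where the route is rejoined; the formaldehyde trapping of step 10 and steps 11 and 12 are bypassed.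

Further compounds
F1 | step 15 | 2-bromo-4-methoxy-6-methylphenol | COc1cc(C)c(O)c(Br)c1
F2 | step 15 | lithium 2-lithio-4-methoxy-6-methylphenoxide | [Li]Oc1c(C)cc(OC)cc1[Li]
F3 | step 8 | ethyl (2E,5R,6E,10E,12R)-12-(tert-butyldimethylsilyloxy)-5-hydroxy-3,7,11,15-tetramethylhexadeca-2,6,10,14-tetraenoate | CCOC(=O)/C=C(\C)C[C@@H](O)/C=C(\C)CC/C=C(\C)[C@H](O[Si](C)(C)C(C)(C)C)CC=C(C)C
F4 | step 8 | ethyl (2E,5R,6E,10E,12R)-5,12-bis(tert-butyldimethylsilyloxy)-3,7,11,15-tetramethylhexadeca-2,6,10,14-tetraenoate | CCOC(=O)/C=C(\C)C[C@@H](O[Si](C)(C)C(C)(C)C)/C=C(\C)CC/C=C(\C)[C@H](O[Si](C)(C)C(C)(C)C)CC=C(C)C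
F5 | step 12 | (1E,4R,5E,9E,11R)-4,11-bis(tert-butyldimethylsilyloxy)-1-iodo-2,6,10,14-tetramethylpentadeca-1,5,9,13-tetraene | I/C=C(\C)C[C@@H](O[Si](C)(C)C(C)(C)C)/C=C(\C)CC/C=C(\C)[C@H](O[Si](C)(C)C(C)(C)C)CC=C(C)C
F6 | step 12 | [(1E,4R,5E,9E,11R)-4,11-bis(tert-butyldimethylsilyloxy)-2,6,10,14-tetramethylpentadeca-1,5,9,13-tetraen-1-yl]lithium | [Li]/C=C(\C)C[C@@H](O[Si](C)(C)C(C)(C)C)/C=C(\C)CC/C=C(\C)[C@H](O[Si](C)(C)C(C)(C)C)CC=C(C)C
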